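## Retrosynthetic overview

1. **Feature.** In the target, O1–C8a=C4a–C4(=O), closed through C3 and C2, is the vinylogous ester of a 2-phenyl-2,3-dihydropyran-4-one (ring C). C8 is the first carbon of an alkyl arm on its enol ether carbon C8a, so ring A lacks only C5, C6 and C7.
2. **Key disconnection.** C4a–C5 and C7–C8 are cut. This gives the (S)-dihydropyranone, whose arm is C8 plus the two-unit chain, and a malonyl dichloride whose central carbon (C6) bears the three-unit chain. O1 already sits on C8a, so the short chain can only end beside O1.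
3. **Order of rings.** Ring C comes first: bought (S)-β-hydroxy ester, Weinreb amide, ynone, gold-catalysed 6-endo closure. Ring A comes second by the annulation. Five benzyl ethers are then removed.
4. **Chains.** One aryl boronate is used twice in an iterative benzylic Suzuki coupling and bromination. The two-unit bromide is the branch point for both halves.

Key step: step 17

**Remarks.** Flavanone numbering (O1, C2, C3, C4, C4a, C5 to C8, C8a) is used for all ring A and ring C atoms, also in precursors.
- "Short-chain aryl" = 2-(benzyloxy)-5-[2-(benzyloxy)benzyl]phenyl.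
- "Short-chain benzyl" = the same aryl plus CH2.
- "Long-chain benzyl" = 2-(benzyloxy)-5-{2-(benzyloxy)-5-[2-(benzyloxy)benzyl]benzyl}benzyl.
- Assumption: the malonyl dichloride cannot be distilled at this size and is used crude.

## Route

Step 1
Reactants: 1 salicyl alcohol
Product: 2 [2-(benzyloxy)phenyl]methanol
Conditions: BnBr, K2CO3, acetone, reflux
Reagents that add atoms: benzyl bromide, BrCc1ccccc1
Why: Williamson ether synthesis; K2CO3 deprotonates only the phenol, so the benzylic alcohol stays free.

Step 2
Reactants: 2 [2-(benzyloxy)phenyl]methanol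
Product: 3 1-(benzyloxy)-2-(bromomethyl)benzene
Conditions: PBr3, Et2O, 0 °C
Reagents that add atoms: phosphorus tribromide, BrP(Br)Br
Why: Bromination of a primary benzylic alcohol through its phosphite ester (SN2 by bromide); the aryl benzyl ether is inert at 0 °C.

Step 3
Reactants: 4 5-bromo-2-hydroxybenzyl alcohol
Product: 5 [2-(benzyloxy)-5-bromophenyl]methanol
Conditions: BnBr, K2CO3, acetone, reflux
Reagents that add atoms: benzyl bromide, BrCc1ccccc1
Why: Williamson ether synthesis, selective for the phenol as in step 1; the aryl bromide is a spectator.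

Step 4
Reactants: 5 [2-(benzyloxy)-5-bromophenyl]methanol
Product: 6 [2-(benzyloxy)-5-(4,4,5,5-tetramethyl-1,3,2-dioxaborolan-2-yl)phenyl]methanol
Conditions: B2pin2, PdCl2(dppf) (3 mol %), KOAc, 1,4-dioxane, 90 °C
Reagents that add atoms: bis(pinacolato)diboron, CC1(C)OB(OC1(C)C)B1OC(C)(C)C(C)(C)O1
Why: Miyaura borylation (oxidative addition of the aryl bromide to zerovalent palladium, then acetate-assisted transmetalation), which tolerates the free primary alcohol and the benzyl ether.

Step 5
Reactants: 3 1-(benzyloxy)-2-(bromomethyl)benzene; 6 [2-(benzyloxy)-5-(4,4,5,5-tetramethyl-1,3,2-dioxaborolan-2-yl)phenyl]methanol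
Product: 7 {2-(benzyloxy)-5-[2-(benzyloxy)benzyl]phenyl}methanol (short-chain alcohol)
Conditions: PdCl2(dppf) (3 mol %), K2CO3, THF/H2O 10:1, 70 °C
Reagents that add atoms: none
Why: Suzuki–Miyaura coupling of a benzylic bromide with an aryl boronate, a standard diarylmethane synthesis; the new CH2–aryl bond lies para to the benzyloxy group because boron sat there.

Step 6
Reactants: 7 short-chain alcohol
Product: 8 1-(benzyloxy)-4-[2-(benzyloxy)benzyl]-2-(bromomethyl)benzene (short-chain bromide)
Conditions: PBr3, Et2O/CH2Cl2, 0 °C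
Reagents that add atoms: phosphorus tribromide, BrP(Br)Br
Why: Bromination through the phosphite ester as in step 2; the bromide is used soon after isolation because ortho-alkoxybenzyl bromides are reactive.

Step 7
Reactants: 8 short-chain bromide; 6 [2-(benzyloxy)-5-(4,4,5,5-tetramethyl-1,3,2-dioxaborolan-2-yl)phenyl]methanol
Product: 9 (2-(benzyloxy)-5-{2-(benzyloxy)-5-[2-(benzyloxy)benzyl]benzyl}phenyl)methanol (long-chain alcohol)
Conditions: PdCl2(dppf) (3 mol %), K2CO3, THF/H2O 10:1, 70 °C
Reagents that add atoms: none
Why: Second benzylic Suzuki–Miyaura coupling with the same boronate, which adds the third hydroxybenzyl unit with the same para-to-oxygen connectivity.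

Step 8
Reactants: 9 long-chain alcohol
Product: 10 1-(benzyloxy)-4-{2-(benzyloxy)-5-[2-(benzyloxy)benzyl]benzyl}-2-(bromomethyl)benzene (long-chain bromide)
Conditions: PBr3, Et2O/CH2Cl2, 0 °C
Reagents that add atoms: phosphorus tribromide, BrP(Br)Br
Why: Bromination through the phosphite ester as in steps 2 and 6.

Step 9
Reactants: 10 long-chain bromide; 11 dimethyl malonate
Product: 13 dimethyl 2-(long-chain benzyl)malonate, via sodium dimethyl malonate 12 (not isolated)
Conditions: 11 (3 equiv), NaH, THF/DMF, 0 °C; then 10, 0 °C → rt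
Reagents that add atoms: none
Why: Malonic ester alkylation (SN2 on a benzylic bromide); the excess of malonate anion suppresses double alkylation.

Step 10
Reactants: 13 dimethyl 2-(long-chain benzyl)malonate
Product: 14 2-(long-chain benzyl)malonic acid
Conditions: KOH, THF/MeOH/H2O, 40 °C; then 1 M HCl, 0 °C
Reagents that add atoms: potassium hydroxide, [K+].[OH-]
Why: Saponification of both methyl esters; acidification and drying in the cold avoid decarboxylation of the malonic acid.

Step 11
Reactants: 14 2-(long-chain benzyl)malonic acid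
Product: 15 2-(long-chain benzyl)malonyl dichloride
Conditions: (COCl)2, DMF (cat.), CH2Cl2, 0 °C → rt; concentrated, used crude
Reagents that add atoms: oxalyl chloride, O=C(Cl)C(=O)Cl
Why: Acid chloride formation through the Vilsmeier-type chloroiminium catalyst, run at or below room temperature so that neither decarboxylation nor loss of HCl sets in.

Step 12
Reactants: 8 short-chain bromide; 16 1-(trimethylsilyl)propyne
Product: 18 trimethyl[4-(short-chain aryl)but-1-yn-1-yl]silane, via lithiated silylpropyne 17 (not isolated)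
Conditions: 16, nBuLi, THF, −78 °C; then 8, −78 → 0 °C
Reagents that add atoms: none
Why: Alkylation of a propargylic carbanion; the silyl group blocks the acetylenic terminus and steers the SN2 attack on the benzylic bromide to the propargyl rather than the allenyl carbon.

Step 13
Reactants: 18 trimethyl[4-(short-chain aryl)but-1-yn-1-yl]silane
Product: 19 1-(benzyloxy)-4-[2-(benzyloxy)benzyl]-2-(but-3-yn-1-yl)benzene (short-chain butyne)
Conditions: K2CO3 (cat.), MeOH/THF, rt
Reagents that add atoms: none
Why: Protodesilylation of an alkynylsilane by methoxide, which touches no other group.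

Step 14
Reactants: 20 ethyl (S)-3-hydroxy-3-phenylpropanoate
Product: 21 (S)-3-hydroxy-N-methoxy-N-methyl-3-phenylpropanamide
Conditions: MeNH(OMe)·HCl, iPrMgCl, THF, −20 → 0 °C; then 1 M HCl, 0 °C
Reagents that add atoms: N,O-dimethylhydroxylamine hydrochloride, CNOC.Cl
Why: Weinreb amide formation by aminolysis of the ester with the magnesium amide; the carbinol carbon (future C2) carries no acidic hydrogen and keeps its bought S configuration.

Step 15
Reactants: 19 short-chain butyne; 21 (S)-3-hydroxy-N-methoxy-N-methyl-3-phenylpropanamide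
Product: 24 (S)-1-hydroxy-1-phenyl-7-(short-chain aryl)hept-4-yn-3-one, via lithium acetylide 22 (not isolated), via chloromagnesium alkoxide 23 (not isolated)
Conditions: 19, nBuLi, THF, −78 °C; 21, iPrMgCl, THF, −40 °C; mixed, −78 → 0 °C; then 1 M HCl, 0 °C
Reagents that add atoms: none
Why: Weinreb ketone synthesis; the hydroxyl is deprotonated beforehand by cheap iPrMgCl so that one equivalent of acetylide suffices, the chelated tetrahedral adduct holds until the quench, and no bond at the stereocentre is touched.

Step 16
Reactants: 24 (S)-1-hydroxy-1-phenyl-7-(short-chain aryl)hept-4-yn-3-one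
Product: 25 (S)-2-phenyl-6-[2-(short-chain aryl)ethyl]-2,3-dihydro-4H-pyran-4-one
Conditions: Ph3PAuNTf2 (3 mol %), CH2Cl2, rt
Reagents that add atoms: none
Why: Gold-catalysed intramolecular hydroalkoxylation of a β-hydroxy ynone; cationic monovalent gold activates the alkyne, the ynone polarisation sends the hydroxyl to the distal alkyne carbon (C8a) in 6-endo-dig mode, and C2 keeps its configuration because only its O–H bond reacts.

Step 17
Reactants: 15 2-(long-chain benzyl)malonyl dichloride; 25 (S)-2-phenyl-6-[2-(short-chain aryl)ethyl]-2,3-dihydro-4H-pyran-4-one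
Product: 29 (S)-5,7-dihydroxy-6-(long-chain benzyl)-8-(short-chain benzyl)flavanone, via chlorocarbonyl ketene 26 (not isolated), via acylketene 27 (not isolated), via dienylketene 28 (not isolated)
Conditions: 15, PhMe, 110 °C, Ar sparge, 1 h; then added slowly to 25 (slight excess), PhMe (0.02 M), 110 °C, Ar sparge; no basic work-up
Reagents that add atoms: none
Why: Proposed new method: thermal loss of HCl turns 15 into chlorocarbonyl ketene 26, which is attacked by C4a, the nucleophilic carbon of the O1–C8a=C4a enol ether of 25 (bond C4a–C5), and a second loss of HCl leaves acylketene 27. In 27 the C8 methylene is vinylogously acidified by the C4 and C5 carbonyls and passes a proton to the C5 oxygen, giving dienylketene 28 with the conjugated array C8=C8a–C4a=C5–C6=C7=O. Ring A closes by thermal disrotatory 6π electrocyclisation of this array (bond C7–C8), and proton shifts then aromatise the ring to the 5,7-diol of 29. The closest known reaction types are the α,α′-double acylation of ketone enol ethers with malonyl dichlorides to phloroglucinol ethers and bicyclic triones (Effenberger cyclisation) and the dienylketene closure that ends a Danheiser benzannulation, and neither has been shown on the deactivated enol ether of a dihydropyranone. No stereocentre is formed, and C2 is kept because no base is present that could open O1–C2 by E1cB and because HCl is swept out with argon before it can ionise that benzylic bond. The step needs closure at carbon C8 rather than at the C4 carbonyl oxygen, and this is secured by the hydrogen bond between the C5 enol OH and the C4 carbonyl in toluene, which turns the ketene arm on C5 towards C8, by the alkylated O1, which blocks the usual pyrone outlet of ketones, and by aromatisation, which makes C-closure irreversible, while the place of the short chain beside O1 follows from the connectivity of 25.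

Step 18
Reactants: 29 (S)-5,7-dihydroxy-6-(long-chain benzyl)-8-(short-chain benzyl)flavanone
Product: 30 sarmentosumin D
Conditions: H2 (1 atm), 10% Pd/C, EtOAc/MeOH, rt
Reagents that add atoms: none
Why: Catalytic hydrogenolysis of five primary aryl benzyl ethers under neutral conditions; these should cleave faster than the secondary ring-bound O1–C2 bond or the chelated C4 ketone, and the absence of acid and base leaves C2 as S.

## Compound list

1 | salicyl alcohol | OCc1ccccc1O | starting material
2 | [2-(benzyloxy)phenyl]methanol | OCc1ccccc1OCc1ccccc1 | intermediate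
3 | 1-(benzyloxy)-2-(bromomethyl)benzene | BrCc1ccccc1OCc1ccccc1 | intermediate
4 | 5-bromo-2-hydroxybenzyl alcohol | OCc1cc(Br)ccc1O | starting material
5 | [2-(benzyloxy)-5-bromophenyl]methanol | OCc1cc(Br)ccc1OCc1ccccc1 | intermediate
6 | [2-(benzyloxy)-5-(4,4,5,5-tetramethyl-1,3,2-dioxaborolan-2-yl)phenyl]methanol | OCc1cc(B2OC(C)(C)C(C)(C)O2)ccc1OCc1ccccc1 | intermediate
7 | {2-(benzyloxy)-5-[2-(benzyloxy)benzyl]phenyl}methanol (short-chain alcohol) | OCc1cc(Cc2ccccc2OCc2ccccc2)ccc1OCc1ccccc1 | intermediate
8 | 1-(benzyloxy)-4-[2-(benzyloxy)benzyl]-2-(bromomethyl)benzene (short-chain bromide) | BrCc1cc(Cc2ccccc2OCc2ccccc2)ccc1OCc1ccccc1 | intermediate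
9 | (2-(benzyloxy)-5-{2-(benzyloxy)-5-[2-(benzyloxy)benzyl]benzyl}phenyl)methanol (long-chain alcohol) | OCc1cc(Cc2cc(Cc3ccccc3OCc3ccccc3)ccc2OCc2ccccc2)ccc1OCc1ccccc1 | intermediate
10 | 1-(benzyloxy)-4-{2-(benzyloxy)-5-[2-(benzyloxy)benzyl]benzyl}-2-(bromomethyl)benzene (long-chain bromide) | BrCc1cc(Cc2cc(Cc3ccccc3OCc3ccccc3)ccc2OCc2ccccc2)ccc1OCc1ccccc1 | intermediate
11 | dimethyl malonate | COC(=O)CC(=O)OC | starting material
12 | sodium dimethyl malonate (not isolated) | [Na+].COC(=O)[CH-]C(=O)OC | intermediate
13 | dimethyl 2-(long-chain benzyl)malonate | COC(=O)C(Cc1cc(Cc2cc(Cc3ccccc3OCc3ccccc3)ccc2OCc2ccccc2)ccc1OCc1ccccc1)C(=O)OC | intermediate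
14 | 2-(long-chain benzyl)malonic acid | OC(=O)C(Cc1cc(Cc2cc(Cc3ccccc3OCc3ccccc3)ccc2OCc2ccccc2)ccc1OCc1ccccc1)C(=O)O | intermediate
15 | 2-(long-chain benzyl)malonyl dichloride | O=C(Cl)C(Cc1cc(Cc2cc(Cc3ccccc3OCc3ccccc3)ccc2OCc2ccccc2)ccc1OCc1ccccc1)C(=O)Cl | intermediate
16 | 1-(trimethylsilyl)propyne | CC#C[Si](C)(C)C | starting material
17 | 3-lithio-1-(trimethylsilyl)propyne (not isolated) | [Li]CC#C[Si](C)(C)C | intermediate
18 | trimethyl[4-(short-chain aryl)but-1-yn-1-yl]silane | C[Si](C)(C)C#CCCc1cc(Cc2ccccc2OCc2ccccc2)ccc1OCc1ccccc1 | intermediate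
19 | 1-(benzyloxy)-4-[2-(benzyloxy)benzyl]-2-(but-3-yn-1-yl)benzene (short-chain butyne) | C#CCCc1cc(Cc2ccccc2OCc2ccccc2)ccc1OCc1ccccc1 | intermediate
20 | ethyl (S)-3-hydroxy-3-phenylpropanoate | CCOC(=O)C[C@H](O)c1ccccc1 | starting material
21 | (S)-3-hydroxy-N-methoxy-N-methyl-3-phenylpropanamide | CON(C)C(=O)C[C@H](O)c1ccccc1 | intermediate
22 | lithium acetylide of 19 (not isolated) | [Li]C#CCCc1cc(Cc2ccccc2OCc2ccccc2)ccc1OCc1ccccc1 | intermediate
23 | chloromagnesium alkoxide of 21 (not isolated) | CON(C)C(=O)C[C@H](O[Mg]Cl)c1ccccc1 | intermediate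
24 | (S)-1-hydroxy-1-phenyl-7-(short-chain aryl)hept-4-yn-3-one | O=C(C[C@H](O)c1ccccc1)C#CCCc1cc(Cc2ccccc2OCc2ccccc2)ccc1OCc1ccccc1 | intermediate
25 | (S)-2-phenyl-6-[2-(short-chain aryl)ethyl]-2,3-dihydro-4H-pyran-4-one | O=C1C[C@@H](c2ccccc2)OC(CCc2cc(Cc3ccccc3OCc3ccccc3)ccc2OCc2ccccc2)=C1 | intermediate
26 | (chlorocarbonyl)(long-chain benzyl)ketene (not isolated) | O=C=C(Cc1cc(Cc2cc(Cc3ccccc3OCc3ccccc3)ccc2OCc2ccccc2)ccc1OCc1ccccc1)C(=O)Cl | intermediate
27 | acylketene: 25 acylated at C4a by the 2-(long-chain benzyl)-3-oxoacryloyl group (not isolated) | O=C=C(Cc1cc(Cc2cc(Cc3ccccc3OCc3ccccc3)ccc2OCc2ccccc2)ccc1OCc1ccccc1)C(=O)C1=C(CCc2cc(Cc3ccccc3OCc3ccccc3)ccc2OCc2ccccc2)O[C@H](c2ccccc2)CC1=O | intermediate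
28 | dienylketene: tautomer of 27 with C5 enol and exocyclic C8=C8a, double-bond geometries mobile (not isolated) | O=C=C(Cc1cc(Cc2cc(Cc3ccccc3OCc3ccccc3)ccc2OCc2ccccc2)ccc1OCc1ccccc1)C(O)=C1C(=O)C[C@@H](c2ccccc2)OC1=CCc1cc(Cc2ccccc2OCc2ccccc2)ccc1OCc1ccccc1 | intermediate
29 | (S)-5,7-dihydroxy-6-(long-chain benzyl)-8-(short-chain benzyl)flavanone | O=C1C[C@@H](c2ccccc2)Oc2c(Cc3cc(Cc4ccccc4OCc4ccccc4)ccc3OCc3ccccc3)c(O)c(Cc3cc(Cc4cc(Cc5ccccc5OCc5ccccc5)ccc4OCc4ccccc4)ccc3OCc3ccccc3)c(O)c21 | intermediate
30 | sarmentosumin D | O=C1C[C@@H](c2ccccc2)Oc2c(Cc3cc(Cc4ccccc4O)ccc3O)c(O)c(Cc3cc(Cc4cc(Cc5ccccc5O)ccc4O)ccc3O)c(O)c21 | target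

## Step count and risks

Total step count: 18.
Longest linear sequence: 11 steps (4 → 5 → 6 → 7 → 8 → 9 → 10 → 13 → 14 → 15 → 29 → 30).

**Step 17 (key step).** Four things may go wrong:
- Acylation at C4a may be too slow on the deactivated enol ether.
- The ketene arm may close through the C4 carbonyl oxygen instead of C8.
- The ketene or acid chloride may be consumed by the neighbouring benzyloxy oxygen of the long chain, with loss of the benzyl group.
- HCl may ionise the benzylic O1–C2 bond and erode the configuration.

The fallback sets out from 7 and 9 and comes back at 30. It gives up the annulation and buys ring A as (S)-pinocembrin (O=C1C[C@@H](c2ccccc2)Oc2cc(O)cc(O)c21). It uses the known Lewis-acid-mediated ortho-quinone-methide Friedel–Crafts hydroxybenzylation of 5,7-dihydroxyflavanones by salicyl-type alcohols. Alcohol 7 is debenzylated (H2, Pd/C, EtOAc, neutral, stopped after the two ether cleavages) to 2-(hydroxymethyl)-4-(2-hydroxybenzyl)phenol F1. This is added slowly to an excess of (S)-pinocembrin with ZnCl2 in dioxane at reflux. This chemistry offers no control between C8 and C6, so both monoadducts are separated by chromatography and assigned by HMBC from the chelated 5-OH. The C8 isomer, (S)-8-[2-hydroxy-5-(2-hydroxybenzyl)benzyl]pinocembrin F2, is kept. Alcohol 9 is debenzylated in the same way to 2-(hydroxymethyl)-4-[2-hydroxy-5-(2-hydroxybenzyl)benzyl]phenol F3. With F2 and ZnCl2 in dioxane, F3 can attack ring A only at C6 and gives 30. The price is the lost regiocontrol, some self-condensation of the phenolic alcohols, and the need to check the enantiopurity by chiral HPLC.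

**Step 15.** Addition of the acetylide to the anionic amide may stall. The magnesium alkoxide may also fragment by retro-aldol cleavage or eliminate on warming. The fallback sets out from 21 and comes back at 24, and it replaces the sacrificial base by a protecting group. Amide 21 is silylated (TESCl, imidazole, CH2Cl2) to (S)-N-methoxy-N-methyl-3-phenyl-3-(triethylsilyloxy)propanamide F4. As a neutral electrophile, F4 takes up one equivalent of acetylide 22 to give (S)-1-phenyl-7-(short-chain aryl)-1-(triethylsilyloxy)hept-4-yn-3-one F5. AcOH/THF/H2O at rt then frees 24.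

**Step 18.** Hydrogenolysis of the benzylic O1–C2 bond, or reduction of the C4 carbonyl, may begin before the fifth benzyl ether has gone. The fallback sets out from 29 and comes back at 30 by a non-reductive route. This is Lewis-acid debenzylation with BCl3 and pentamethylbenzene as cation scavenger in CH2Cl2 at −78 °C. There O1, whose lone pair is tied up in the vinylogous ester, should bind boron less well than the chain ethers. No new compound arises on this way (F0).

## Further compounds

F1 | step 17 | 2-(hydroxymethyl)-4-(2-hydroxybenzyl)phenol | OCc1cc(Cc2ccccc2O)ccc1O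
F2 | step 17 | (S)-8-[2-hydroxy-5-(2-hydroxybenzyl)benzyl]pinocembrin | O=C1C[C@@H](c2ccccc2)Oc2c(Cc3cc(Cc4ccccc4O)ccc3O)c(O)cc(O)c21
F3 | step 17 | 2-(hydroxymethyl)-4-[2-hydroxy-5-(2-hydroxybenzyl)benzyl]phenol | OCc1cc(Cc2cc(Cc3ccccc3O)ccc2O)ccc1O
F4 | step 15 | (S)-N-methoxy-N-methyl-3-phenyl-3-(triethylsilyloxy)propanamide | CON(C)C(=O)C[C@H](O[Si](CC)(CC)CC)c1ccccc1
F5 | step 15 | (S)-1-phenyl-7-(short-chain aryl)-1-(triethylsilyloxy)hept-4-yn-3-one | O=C(C[C@H](O[Si](CC)(CC)CC)c1ccccc1)C#CCCc1cc(Cc2ccccc2OCc2ccccc2)ccc1OCc1ccccc1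
F0 | step 18 | none | none
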